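The earlier runs and the new flask come from a simulation for an exercise; scatter was added.

A small charge, 0.800 equiv of incoming ligand in gamma, made me doubt the bench rule: pseudo-first-order decay of starting complex, with c(incoming ligand) held at its charge.

| setting | south | south-east | gamma | epsilon | delta |
|---|---|---|---|---|---|
| starting complex | 0.054 M | 0.054 M | 0.054 M | 0.054 M | 0.054 M |
| incoming ligand | 1.1 equiv | 4 equiv | 0.800 equiv | 1.50 equiv | 3.00 equiv |
| remark | run made earlier | run made earlier |  |  |  |
| time |  |  | 3.0 min | 3.0 min | 3.0 min |

| run | time / s | complex with one exchanged / % | complex with four exchanged / % | starting complex / % |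
|---|---|---|---|---|
| south | 10.0 | 6 | 0 | 92 |
| south | 12.0 | 6 | 0 | 99 |
| south | 15.0 | 5 | 3 | 97 |
| south | 25.0 | 7 | 0 | 91 |
| south | 40.0 | 10 | 0 | 88 |
| south | 60.0 | 10 | 0 | 81 |
| south | 90.0 | 20 | 3 | 75 |
| south-east | 12.0 | 14 | 0 | 89 |
| south-east | 25.0 | 21 | 0 | 81 |
| south-east | 40.0 | 31 | 3 | 64 |
| south-east | 50.0 | 32 | 2 | 59 |
| south-east | 60.0 | 31 | 4 | 54 |
| south-east | 80.0 | 34 | 5 | 45 |
| south-east | 90.0 | 33 | 8 | 39 |

(scatter of a reading: 2 percentage points)

- reactions considered so far: starting complex + incoming ligand <-> leaving ligand + complex with one exchanged; complex with one exchanged + incoming ligand <-> leaving ligand + complex with two exchanged; complex with two exchanged + incoming ligand <-> leaving ligand + complex with three exchanged; complex with three exchanged + incoming ligand <-> leaving ligand + complex with four exchanged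

- how much complex with one exchanged is there at the end, in percent of the starting complex charged: for each flask in turn (gamma, epsilon, delta)

From the fraction of starting complex left at 90.0 s in the south-east run, I read

k = −ln(left) / (c(incoming ligand) t) = 0.0484 /M/s

So I turned the rule around. If every complex form takes up incoming ligand at about k, the ligand decays pseudo-first-order in c(starting complex) as charged, whatever its own equivalents:

λ = k c(starting complex) t

The border of the bench rule is this ratio of the time to the ligand's lifetime. It must be small, but in the south-east run it was already 0.235. Correcting for that fall gave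

k = 0.0544 /M/s

and at 3.0 min

λ = 0.528

I call the fraction of incoming ligand left f, here 59.0 %, the ligand survival. Gamma, epsilon and delta differ in equivalents, not in c(starting complex) or time, so I reckoned the same f for all of them. The mean ligand is then its charge times

(first level minus f) / λ = 0.777

For epsilon, I reckoned 45.3 % of starting complex left by the bench rule and 54.0 % left with my mean ligand.

The forecast gave 21 %, 29 % and 31 % of complex with one exchanged, “the last close to its maximum”.

The flasks gave 22.5 %, 30.6 % and 31.5 %, within the margin.

    starting complex + incoming ligand ⇌ leaving ligand + complex with one exchanged (K = 1.90, k = 0.0540 /M/s)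
    complex with one exchanged + incoming ligand ⇌ leaving ligand + complex with two exchanged (K = 22.0, k = 0.0580 /M/s)
    complex with two exchanged + incoming ligand ⇌ leaving ligand + complex with three exchanged (K = 0.700, k = 0.250 /M/s)
    complex with three exchanged + incoming ligand ⇌ leaving ligand + complex with four exchanged (K = 1.80, k = 0.120 /M/s)

Incoming ligand left stood at 58 % in epsilon and 57 % in delta, against f of 59.0 %, though delta had twice the equivalents of epsilon; starting complex left in epsilon was 57 %. Holding the ligand at its charge moved complex with one exchanged in epsilon from 30.6 % to 32.8 %, so that fall is not the reason for its height. The main reason is the time of the reading: ten times later, epsilon held 14.2 % of complex with one exchanged instead of 30.6 %.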